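**Assumptions:**
- (S)-5-(hydroxymethyl)furan-2(5H)-one (from D-ribonolactone or levoglucosenone), (S)-2,3-O-isopropylideneglyceraldehyde (from (R)-solketal), 4-bromo-2-methoxyphenol and syringaldehyde are purchased.
- The target is a medioresinol-type all-exo furofuran (7S,7'S,8R,8'R) carrying an erythro (7''S,8''R) guaiacylglycerol 8''-O-4' ether on the syringyl ring.
- Ar = 4-(tert-butyldiphenylsilyloxy)-3-methoxyphenyl.

## Retrosynthetic overview
1. Target 19 comes from global desilylation of 18. Compound 18 comes from acid cyclodehydration of diol 17, which closes ring A under thermodynamic all-exo control.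
2. Diol 17 comes from ArMgBr plus lactol 16. Lactol 16 comes from periodate cleavage of triol 15, which excises the CH2O unit of the butenolide. Triol 15 comes from reduction of lactone 14.
3. Lactone 14 comes from a photochemical [3+2] of the carbonyl-ylide equivalent of aryl epoxide 11 with (S)-butenolide benzoate 13. This forms ring B first and sets C8/C8' cis and anti to CH2OBz.
4. Epoxide 11 comes from aldehyde 10. Aldehyde 10 is made by Mitsunobu inversion of the threo alcohol 8 (from glyceraldehyde acetonide 3 plus Ar) onto syringaldehyde.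
5. Ring order: ring B (photochemical), then ring A (acid).

## Route

**Step 1**
Reactants: 1 (4-bromo-2-methoxyphenol)
Product: 2 (tert-butyl(4-bromo-2-methoxyphenoxy)diphenylsilane)
Conditions: TBDPSCl, imidazole, DMF, 25 °C
Reagents that add atoms: TBDPSCl, CC(C)(C)[Si](Cl)(c1ccccc1)c1ccccc1
Why: Silyl protection of the phenol gives an aryl bromide that forms a Grignard reagent cleanly and is used twice (Steps 2 and 13).

**Step 2**
Reactants: 2 (as ArMgBr), 3 ((S)-2,2-dimethyl-1,3-dioxolane-4-carbaldehyde)
Product: 4 (aryl(dioxolanyl)methanol, epimeric at the carbinol, (S) at the dioxolane carbon)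
Conditions: 2, Mg, THF, 65 °C; then 3, THF, −78 → 0 °C
Reagents that add atoms: none
Why: Grignard addition to the aldehyde; the carbinol ratio is irrelevant because both epimers are oxidised to the same ketone in Step 3, and the (S) centre is carried from 3.

**Step 3**
Reactants: 4
Product: 5 (aryl ketone with the (S)-dioxolane)
Conditions: Dess–Martin periodinane, NaHCO3, CH2Cl2, 0 → 25 °C
Reagents that add atoms: none
Why: Dess–Martin oxidation removes the unselective carbinol centre and leaves the glyceraldehyde-derived centre intact.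

**Step 4**
Reactants: 5
Product: 6 ((S)-aryl[(S)-dioxolanyl]methanol, the 7''S,8''S threo alcohol)
Conditions: L-Selectride, THF, −78 °C
Reagents that add atoms: none (hydride only)
Why: Non-chelating Felkin–Anh reduction with a bulky borohydride sets the new carbinol centre from the adjacent (S) centre, giving the syn (7''S,8''S) isomer.

**Step 5**
Reactants: 6
Product: 7 ((1S,2S)-1-Ar-propane-1,2,3-triol)
Conditions: 80% aq. AcOH, 40 °C
Reagents that add atoms: none
Why: Mild acetonide hydrolysis; both stereocentres are untouched and the aryl silyl ether survives.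

**Step 6**
Reactants: 7
Product: 8 ((4S,5S)-2,2-di-tert-butyl-4-Ar-1,3,2-dioxasilinan-5-ol)
Conditions: tBu2Si(OTf)2, 2,6-lutidine, DMF/CH2Cl2, −40 → 0 °C
Reagents that add atoms: di-tert-butylsilyl bis(triflate), CC(C)(C)[Si](OS(=O)(=O)C(F)(F)F)(OS(=O)(=O)C(F)(F)F)C(C)(C)C
Why: A 1,3-diol silylene protects the benzylic and primary hydroxyls and leaves the secondary 8''-OH free; it is stable to hydride, Grignard, periodate and mild acid.

**Step 7**
Reactants: 8, 9 (syringaldehyde)
Product: 10 (4-{[(4S,5R)-2,2-di-tert-butyl-4-Ar-1,3,2-dioxasilinan-5-yl]oxy}-3,5-dimethoxybenzaldehyde)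
Conditions: PPh3, DIAD, THF, 0 → 25 °C
Reagents that add atoms: none
Why: Mitsunobu SN2 of the acidic phenol inverts C8'' from S to R, giving the erythro (7''S,8''R) ether.

**Step 8**
Reactants: 10
Product: 11 (2-aryl-oxirane carrying the protected side chain; epoxide carbon undefined)
Conditions: Me3S+ I−, NaH, DMSO/THF, 0 → 25 °C
Reagents that add atoms: trimethylsulfonium iodide, C[S+](C)C.[I-] (adds CH2)
Why: Corey–Chaykovsky epoxidation; the epoxide stereocentre is irrelevant because it is erased in the next step.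

**Step 9**
Reactants: 12 ((S)-5-(hydroxymethyl)furan-2(5H)-one)
Product: 13 ([(2S)-5-oxo-2,5-dihydrofuran-2-yl]methyl benzoate)
Conditions: BzCl, pyridine, CH2Cl2, 0 °C
Reagents that add atoms: benzoyl chloride, O=C(Cl)c1ccccc1
Why: The ester masks the OH so it cannot trap the ylide, is removed by hydride in Step 11, and keeps the γ-stereocentre.

**Step 10**
Reactants: 11, 13
Product: 14 (cis-fused tetrahydrofuro[3,4-c]furan-1-one, 3-CH2OBz, 6-Ar', all stereocentres as in the SMILES)
Conditions: 11 (1 equiv), 13 (3 equiv), Mes-Acr-Me+ BF4− (5 mol %), MeCN/CH2Cl2 1:1, blue LEDs (450 nm), Ar, 25 °C, 24 h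
Reagents that add atoms: none
Why: Proposed new method: acridinium-photocatalysed C–C cleavage of the electron-rich aryl epoxide radical cation gives ArCH=O+–CH2• / the carbonyl ylide ArCH–O–CH2 after back electron transfer. The CH2 end bonds to the butenolide β-carbon and the ArCH end to the α-carbon in a suprafacial [3+2], giving the cis-fused bicycle (8R,8'S) by attack anti to the CH2OBz group. The closest known reactions are photoinduced-electron-transfer carbonyl-ylide generation from 2,3-diaryloxiranes with dipolar cycloaddition, and photocatalytic epoxide/alkene formal [3+2]. The aryl prefers exo and is corrected in Step 14 if not.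

**Step 11**
Reactants: 14
Product: 15 (THF triol: 2-Ar', with 3-CH(OH)CH2OH and 4-CH2OH, cis)
Conditions: LiAlH4, THF, −10 → 0 °C
Reagents that add atoms: none
Why: Hydride reduces the lactone and the benzoate, releasing the vicinal diol (C7–C6) and the primary C9'-OH without affecting the stereocentres.

**Step 12**
Reactants: 15
Product: 16 (bicyclic lactol, anomeric carbon undefined)
Conditions: NaIO4, THF/H2O 4:1, 0 → 25 °C
Reagents that add atoms: none
Why: Malaprade cleavage removes the CH2O of the butenolide unit and destroys its stereocentre. The resulting aldehyde is the future C7 and is held as a cis-fused lactol with C9'-OH, so C8 cannot epimerise to the trans isomer.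

**Step 13**
Reactants: 16, 2 (as ArMgBr)
Product: 17 (diol: 3-CH(OH)Ar on the THF ring, 4-CH2OH, C7 epimeric)
Conditions: 2 (3.5 equiv), Mg, THF; add 16, −78 → 0 °C; then aq NH4Cl
Reagents that add atoms: none
Why: Grignard addition to the open aldehyde tautomer installs the guaiacyl ring; the C7 ratio does not matter because that centre is re-set in Step 14.

**Step 14**
Reactants: 17
Product: 18 (silyl-protected all-exo furofuran)
Conditions: TsOH·H2O (0.2 equiv), CH2Cl2, 4 Å MS, 25 °C
Reagents that add atoms: none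
Why: Acid-catalysed SN1 cyclodehydration, in which the primary OH captures the benzylic cation of the electron-rich p-siloxyaryl carbinol. Reversible benzylic ionisation lets C7 and C7' equilibrate to the thermodynamically preferred exo,exo isomer on the fixed cis (8R,8'R) fusion, giving (7S,7'S).

**Step 15**
Reactants: 18
Product: 19 (Hedyotol C)
Conditions: TBAF, AcOH, THF, 0 → 25 °C
Reagents that add atoms: none
Why: Fluoride removes both aryl TBDPS groups and the silylene in one step; AcOH buffering avoids base-mediated β-aryl ether problems.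

## Compound list
1 | 4-bromo-2-methoxyphenol | COc1cc(Br)ccc1O | starting material
2 | tert-butyl(4-bromo-2-methoxyphenoxy)diphenylsilane | COc1cc(Br)ccc1O[Si](c2ccccc2)(c2ccccc2)C(C)(C)C | intermediate
3 | (S)-2,2-dimethyl-1,3-dioxolane-4-carbaldehyde | O=C[C@@H]1COC(C)(C)O1 | starting material
4 | aryl((S)-dioxolanyl)methanol, carbinol epimers | COc1cc(C(O)[C@@H]2COC(C)(C)O2)ccc1O[Si](c1ccccc1)(c1ccccc1)C(C)(C)C | intermediate
5 | aryl (S)-dioxolanyl ketone | COc1cc(C(=O)[C@@H]2COC(C)(C)O2)ccc1O[Si](c1ccccc1)(c1ccccc1)C(C)(C)C | intermediate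
6 | (S)-aryl[(S)-dioxolanyl]methanol | COc1cc([C@H](O)[C@@H]2COC(C)(C)O2)ccc1O[Si](c1ccccc1)(c1ccccc1)C(C)(C)C | intermediate
7 | (1S,2S)-1-Ar-propane-1,2,3-triol | COc1cc([C@H](O)[C@@H](O)CO)ccc1O[Si](c1ccccc1)(c1ccccc1)C(C)(C)C | intermediate
8 | (4S,5S)-2,2-di-tert-butyl-4-Ar-1,3,2-dioxasilinan-5-ol | O[C@H]1CO[Si](C(C)(C)C)(C(C)(C)C)O[C@H]1c1ccc(O[Si](c2ccccc2)(c2ccccc2)C(C)(C)C)c(OC)c1 | intermediate
9 | syringaldehyde | COc1cc(C=O)cc(OC)c1O | starting material
10 | aryl ether aldehyde (4S,5R silylene) | O=Cc1cc(OC)c(O[C@@H]2CO[Si](C(C)(C)C)(C(C)(C)C)O[C@H]2c2ccc(O[Si](c3ccccc3)(c3ccccc3)C(C)(C)C)c(OC)c2)c(OC)c1 | intermediate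
11 | 2-aryl-oxirane with protected side chain | C1OC1c1cc(OC)c(O[C@@H]2CO[Si](C(C)(C)C)(C(C)(C)C)O[C@H]2c2ccc(O[Si](c3ccccc3)(c3ccccc3)C(C)(C)C)c(OC)c2)c(OC)c1 | intermediate
12 | (S)-5-(hydroxymethyl)furan-2(5H)-one | O=C1C=C[C@@H](CO)O1 | starting material
13 | [(2S)-5-oxo-2,5-dihydrofuran-2-yl]methyl benzoate | O=C1C=C[C@@H](COC(=O)c2ccccc2)O1 | intermediate
14 | cis-fused furo[3,4-c]furan-1-one lactone (benzoate) | O=C1O[C@H](COC(=O)c2ccccc2)[C@H]3CO[C@H](c4cc(OC)c(O[C@@H]5CO[Si](C(C)(C)C)(C(C)(C)C)O[C@H]5c5ccc(O[Si](c6ccccc6)(c6ccccc6)C(C)(C)C)c(OC)c5)c(OC)c4)[C@@H]13 | intermediate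
15 | THF triol | OC[C@@H](O)[C@H]1CO[C@H](c2cc(OC)c(O[C@@H]3CO[Si](C(C)(C)C)(C(C)(C)C)O[C@H]3c3ccc(O[Si](c4ccccc4)(c4ccccc4)C(C)(C)C)c(OC)c3)c(OC)c2)[C@H]1CO | intermediate
16 | bicyclic lactol, anomeric centre undefined | OC1OC[C@H]2[C@@H]1CO[C@@H]2c3cc(OC)c(O[C@@H]4CO[Si](C(C)(C)C)(C(C)(C)C)O[C@H]4c4ccc(O[Si](c5ccccc5)(c5ccccc5)C(C)(C)C)c(OC)c4)c(OC)c3 | intermediate
17 | THF diol, benzylic carbinol undefined | OC(c1ccc(O[Si](c2ccccc2)(c2ccccc2)C(C)(C)C)c(OC)c1)[C@H]3CO[C@H](c4cc(OC)c(O[C@@H]5CO[Si](C(C)(C)C)(C(C)(C)C)O[C@H]5c5ccc(O[Si](c6ccccc6)(c6ccccc6)C(C)(C)C)c(OC)c5)c(OC)c4)[C@H]3CO | intermediate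
18 | silyl-protected furofuran | COc1cc([C@H]2OC[C@H]3[C@@H]2CO[C@@H]3c2cc(OC)c(O[C@@H]4CO[Si](C(C)(C)C)(C(C)(C)C)O[C@H]4c4ccc(O[Si](c5ccccc5)(c5ccccc5)C(C)(C)C)c(OC)c4)c(OC)c2)ccc1O[Si](c2ccccc2)(c2ccccc2)C(C)(C)C | intermediate
19 | Hedyotol C | COc1cc([C@H]2OC[C@H]3[C@@H]2CO[C@@H]3c2cc(OC)c(O[C@H](CO)[C@@H](O)c3ccc(O)c(OC)c3)c(OC)c2)ccc1O | target

## Totals
Total steps: 15. Longest linear sequence: 14 (Steps 1–8, 10–15).

## Three steps most likely to fail
1. **Step 10 (proposed new [3+2]).** Risks are the ylide/radical-cation regiochemistry, exo/endo selectivity, and oxidation of the other electron-rich arene in the side chain.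
   Fallback (known chemistry): anti-selective conjugate addition of the α-alkoxyalkyllithium from Bu3SnCH2OCH(OMe)Ar' (Still tin–lithium exchange) to 13. Lewis-acid ionisation of the mixed acetal then closes ring B onto the enolate intramolecularly, giving the same cis-fused lactone 14.
2. **Step 7 (Mitsunobu on the hindered silylene alcohol).** SN2 at this secondary centre may be slow or give elimination.
   Fallback: take the erythro (8''R) alcohol from the Felkin adduct of (R)-glyceraldehyde acetonide and arylate it by Cu/ligand Ullmann coupling with 4-iodo-3,5-dimethoxybenzaldehyde, which proceeds with retention at carbon.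
3. **Step 14 (acid cyclodehydration and equilibration to all-exo).** The acid may give a mixture of C7/C7' epimers or a partial loss of protecting groups.
   Fallback: separate the C7 epimers of 17 and close ring A by primary tosylation and KOtBu Williamson cyclisation, which retains C7, while C7' keeps the configuration set in Step 10.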